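**Plan**

1. Retrosynthesis: the C3–O ester bond is cut first, which splits off (Z)-4-acetoxy-2-methylbut-2-enoic acid. The C2–C3 bond of the dihydrofuran ring and the C–CH3 bond of the isopropenyl group are then cut in one operation, leading back to an ortho-(allenyloxy)benzaldehyde and Me2Zn.
2. Enabling feature: C3 is a benzylic carbinol carbon ortho to the ring oxygen O1, and C2 carries O1 and a 1-methylvinyl group. C3(OH)–C2–C(CH3)=CH2 is therefore a homoallylic alcohol whose tether (C3a, C7a, O1) is an aryl allenyl ether of a salicylaldehyde.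
3. Forward order: the benzene ring is bought with Br, CHO and both OH groups in place. The acetyl group enters masked as 1-ethoxyvinyl, the propargyl ether is isomerised to the allenyl ether while the aldehyde rests at the alcohol level, both carbonyl groups are released, and nickel then closes the dihydrofuran ring.
4. Stereochemistry: the cis C2/C3 relationship comes from a cis-fused oxanickelacycle, the absolute configuration from a chiral phosphoramidite on nickel, and the Z-enoate from a Z-selective Horner–Wadsworth–Emmons reaction in a separate branch.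
5. End game: Yamaguchi esterification of the C3 alcohol, then buffered fluoride removal of the phenol silyl ether.

Key step: step 7

Assumption: the sense of induction of the chiral phosphoramidite in step 7 cannot be predicted with certainty. Both ligand enantiomers are accessible, and the one that gives the (2S,3S) alcohol would be used.

**Step 1**
Reactants: 1 5-bromo-2,4-dihydroxybenzaldehyde
Product: 2 5-bromo-2-hydroxy-4-[(triisopropylsilyl)oxy]benzaldehyde
Conditions: TIPSCl (1.05 equiv), imidazole, CH2Cl2, 0 °C
Reagents that add atoms: triisopropylsilyl chloride, CC(C)[Si](Cl)(C(C)C)C(C)C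
Why: Selective O-silylation of the more acidic, non-chelated 4-OH (para to the formyl group), while the 2-OH stays hydrogen-bonded to the aldehyde and free.

**Step 2**
Reactants: 2 5-bromo-2-hydroxy-4-[(triisopropylsilyl)oxy]benzaldehyde; 3 tributyl(1-ethoxyethenyl)stannane
Product: 4 5-(1-ethoxyethenyl)-2-hydroxy-4-[(triisopropylsilyl)oxy]benzaldehyde
Conditions: PdCl2(PPh3)2 (5 mol %), toluene, 100 °C; chromatography on Et3N-deactivated silica
Reagents that add atoms: none
Why: Stille coupling of the aryl bromide with the α-alkoxyvinylstannane should install the acetyl group in a masked, base-stable form.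

**Step 3**
Reactants: 4 5-(1-ethoxyethenyl)-2-hydroxy-4-[(triisopropylsilyl)oxy]benzaldehyde; 5 prop-2-yn-1-ol
Product: 6 5-(1-ethoxyethenyl)-2-(prop-2-yn-1-yloxy)-4-[(triisopropylsilyl)oxy]benzaldehyde
Conditions: PPh3, DIAD, THF, 0 °C to rt
Reagents that add atoms: none
Why: Mitsunobu etherification of the acidic chelated phenol with a primary alcohol runs under neutral conditions that should spare the aryl silyl ether and the enol ether.

**Step 4**
Reactants: 6 5-(1-ethoxyethenyl)-2-(prop-2-yn-1-yloxy)-4-[(triisopropylsilyl)oxy]benzaldehyde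
Product: 7 [5-(1-ethoxyethenyl)-2-(prop-2-yn-1-yloxy)-4-[(triisopropylsilyl)oxy]phenyl]methanol
Conditions: NaBH4, EtOH/THF, 0 °C
Reagents that add atoms: none
Why: Chemoselective hydride reduction parks the aldehyde carbon at the alcohol level, so that it is an inert alkoxide under the base of the next step.

**Step 5**
Reactants: 7 [5-(1-ethoxyethenyl)-2-(prop-2-yn-1-yloxy)-4-[(triisopropylsilyl)oxy]phenyl]methanol
Product: 9 1-[5-(hydroxymethyl)-4-(propa-1,2-dien-1-yloxy)-2-[(triisopropylsilyl)oxy]phenyl]ethan-1-one, via allenyl enol ether 8 (not isolated)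
Conditions: KOt-Bu (2 equiv), THF, 0 °C to rt; then 0.1 M aq. HCl, THF, 0 °C, short contact
Reagents that add atoms: water, O
Why: Base-mediated propargyl-to-allenyl ether isomerisation (prototropic rearrangement) is followed by acid hydrolysis of the α-alkoxystyrene, which should be protonated far faster than the electron-poor aryloxyallene.

**Step 6**
Reactants: 9 1-[5-(hydroxymethyl)-4-(propa-1,2-dien-1-yloxy)-2-[(triisopropylsilyl)oxy]phenyl]ethan-1-one
Product: 10 5-acetyl-2-(propa-1,2-dien-1-yloxy)-4-[(triisopropylsilyl)oxy]benzaldehyde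
Conditions: activated MnO2, CH2Cl2, rt
Reagents that add atoms: none
Why: MnO2 oxidation of the benzylic alcohol to the aldehyde is neutral and should leave the allenyl ether, the ketone and the silyl ether untouched.

**Step 7**
Reactants: 10 5-acetyl-2-(propa-1,2-dien-1-yloxy)-4-[(triisopropylsilyl)oxy]benzaldehyde
Product: 12 1-[(2S,3S)-3-hydroxy-2-(prop-1-en-2-yl)-6-[(triisopropylsilyl)oxy]-2,3-dihydro-1-benzofuran-5-yl]ethan-1-one, via methylzinc alkoxide 11 (not isolated)
Conditions: Ni(cod)2 (10 mol %), SIPHOS-PE (spirobiindanediol phosphoramidite with a bis(1-phenylethyl)amino group, 12 mol %; the enantiomer that gives (2S,3S)-12), Me2Zn (2.5 equiv), THF, 0 °C, slow addition of 10; sat. aq. NH4Cl; Et3N-deactivated silica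
Reagents that add atoms: dimethylzinc, C[Zn]C
Why: Proposed new method: zerovalent nickel carrying one chiral phosphoramidite binds the aldehyde and the proximal C=C of the O-allenyl ether and couples them oxidatively to an oxanickelacycle (Ni–O on C3, Ni–C on the central allene carbon), Me2Zn then transfers a methyl group to nickel, and C–CH3 reductive elimination releases the isopropenyl group and the zinc alkoxide 11; the closest known reaction type is the nickel-catalysed alkylative cyclisation of allenyl aldehydes with organozincs, which gives cis-2-(alk-1-en-2-yl)cycloalkanols, combined with the enantioselective nickel/spiro-phosphoramidite alkylative coupling of alkynes and aldehydes with Me2Zn. The dihydrofuran ring closes in a 5-exo mode, the aldehyde carbon bonding to the allene carbon that carries O1 while both the C=O and the remaining C=CH2 stay exocyclic. C2 and C3 are set together: the cis relationship follows from the cis-fused bicyclic nickelacycle, in which the C3 oxygen and the C2 alkenyl carbon must reach nickel from the same face, and the absolute sense follows from the ligand in the oxidative cyclisation, which is the C–C bond-forming and enantio-determining event. Regioselectivity for the proximal allene carbon is secured by the three-atom tether (C3a, C7a, O1), which allows only the five-membered ring; methyl rather than hydride transfer is secured because Zn–CH3 has no β-hydrogen; and the aldehyde should react before the aryl methyl ketone because it is the more electrophilic carbonyl and the only one within reach of the allene. What is new is ligand control of this cyclisation and the use of an aryloxyallene; a racemic background can only come from ligand-free nickel, which the slight excess of ligand should suppress.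

**Step 8**
Reactants: 13 tert-butyl bromoacetate; 14 diphenyl phosphite
Product: 15 tert-butyl 2-(diphenoxyphosphoryl)acetate
Conditions: Et3N, CH2Cl2, 0 °C to rt
Reagents that add atoms: none
Why: Michaelis–Becker-type P-alkylation of the diaryl phosphite with the reactive α-bromo ester should give the diaryl phosphonoacetate needed for Z-selective olefination.

**Step 9**
Reactants: 15 tert-butyl 2-(diphenoxyphosphoryl)acetate
Product: 16 tert-butyl 2-(diphenoxyphosphoryl)propanoate (racemic)
Conditions: NaH (1.0 equiv), DMSO, rt; then MeI (1.0 equiv)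
Reagents that add atoms: iodomethane, CI
Why: C-alkylation of the stabilised phosphonate carbanion with one equivalent of MeI introduces the α-methyl group of the later enoate.

**Step 10**
Reactants: 17 (Z)-but-2-ene-1,4-diyl diacetate
Product: 19 2-oxoethyl acetate, via ozonide 18 (not isolated)
Conditions: O3, CH2Cl2, −78 °C; then Me2S, −78 °C to rt
Reagents that add atoms: ozone, [O-][O+]=O
Why: Ozonolysis with reductive work-up cleaves the symmetrical alkene into two molecules of the acetoxy aldehyde, so the acetate is in place before the Z-enoate exists.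

**Step 11**
Reactants: 16 tert-butyl 2-(diphenoxyphosphoryl)propanoate; 19 2-oxoethyl acetate
Product: 20 tert-butyl (2Z)-4-(acetyloxy)-2-methylbut-2-enoate
Conditions: NaH, THF, 0 °C; then 19, −78 °C to 0 °C
Reagents that add atoms: none
Why: Horner–Wadsworth–Emmons olefination with a diaryl phosphonate should be Z-selective (fast, irreversible collapse of the syn adduct, helped by the bulky tert-butyl ester), placing the ester and CH2OAc groups cis.

**Step 12**
Reactants: 20 tert-butyl (2Z)-4-(acetyloxy)-2-methylbut-2-enoate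
Product: 21 (2Z)-4-(acetyloxy)-2-methylbut-2-enoic acid
Conditions: TFA/CH2Cl2 (1:3), 0 °C to rt
Reagents that add atoms: none
Why: Acidolysis of the tert-butyl ester frees the acid without touching the primary acetate, and a free Z-4-hydroxy acid, which would lactonise, is never formed.

**Step 13**
Reactants: 12 1-[(2S,3S)-3-hydroxy-2-(prop-1-en-2-yl)-6-[(triisopropylsilyl)oxy]-2,3-dihydro-1-benzofuran-5-yl]ethan-1-one; 21 (2Z)-4-(acetyloxy)-2-methylbut-2-enoic acid
Product: 23 (2S,3S)-5-acetyl-2-(prop-1-en-2-yl)-6-[(triisopropylsilyl)oxy]-2,3-dihydro-1-benzofuran-3-yl (2Z)-4-(acetyloxy)-2-methylbut-2-enoate, via mixed anhydride 22 (not isolated)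
Conditions: 21, 2,4,6-trichlorobenzoyl chloride, Et3N, toluene, rt; then 12, DMAP, toluene, 0 °C to rt
Reagents that add atoms: 2,4,6-trichlorobenzoyl chloride, O=C(Cl)c1c(Cl)cc(Cl)cc1Cl (its atoms stay in intermediate 22 only)
Why: Yamaguchi esterification acylates the hindered secondary benzylic alcohol at the less shielded enoyl carbonyl of the mixed anhydride, with retention at C3 because the C3–O bond is not broken.

**Step 14**
Reactants: 23 (2S,3S)-5-acetyl-2-(prop-1-en-2-yl)-6-[(triisopropylsilyl)oxy]-2,3-dihydro-1-benzofuran-3-yl (2Z)-4-(acetyloxy)-2-methylbut-2-enoate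
Product: 24 (2S,3S)-5-acetyl-6-hydroxy-2-(prop-1-en-2-yl)-2,3-dihydro-1-benzofuran-3-yl (2Z)-4-(acetyloxy)-2-methylbut-2-enoate
Conditions: TBAF, AcOH (1:1.2), THF, 0 °C
Reagents that add atoms: none
Why: Buffered fluoride cleavage of the aryl silyl ether is near neutral, so the benzylic ester, the allylic acetate and the Z-enoate should survive and the phenol is released into its hydrogen bond with the acetyl group.

**Compound list**

1 | 5-bromo-2,4-dihydroxybenzaldehyde | O=Cc1cc(Br)c(O)cc1O | starting material
2 | 5-bromo-2-hydroxy-4-[(triisopropylsilyl)oxy]benzaldehyde | O=Cc1cc(Br)c(O[Si](C(C)C)(C(C)C)C(C)C)cc1O | intermediate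
3 | tributyl(1-ethoxyethenyl)stannane | CCCC[Sn](CCCC)(CCCC)C(=C)OCC | starting material
4 | 5-(1-ethoxyethenyl)-2-hydroxy-4-[(triisopropylsilyl)oxy]benzaldehyde | C=C(OCC)c1cc(C=O)c(O)cc1O[Si](C(C)C)(C(C)C)C(C)C | intermediate
5 | prop-2-yn-1-ol | C#CCO | starting material
6 | 5-(1-ethoxyethenyl)-2-(prop-2-yn-1-yloxy)-4-[(triisopropylsilyl)oxy]benzaldehyde | C=C(OCC)c1cc(C=O)c(OCC#C)cc1O[Si](C(C)C)(C(C)C)C(C)C | intermediate
7 | [5-(1-ethoxyethenyl)-2-(prop-2-yn-1-yloxy)-4-[(triisopropylsilyl)oxy]phenyl]methanol | C=C(OCC)c1cc(CO)c(OCC#C)cc1O[Si](C(C)C)(C(C)C)C(C)C | intermediate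
8 | [5-(1-ethoxyethenyl)-2-(propa-1,2-dien-1-yloxy)-4-[(triisopropylsilyl)oxy]phenyl]methanol | C=C(OCC)c1cc(CO)c(OC=C=C)cc1O[Si](C(C)C)(C(C)C)C(C)C | intermediate
9 | 1-[5-(hydroxymethyl)-4-(propa-1,2-dien-1-yloxy)-2-[(triisopropylsilyl)oxy]phenyl]ethan-1-one | CC(=O)c1cc(CO)c(OC=C=C)cc1O[Si](C(C)C)(C(C)C)C(C)C | intermediate
10 | 5-acetyl-2-(propa-1,2-dien-1-yloxy)-4-[(triisopropylsilyl)oxy]benzaldehyde | CC(=O)c1cc(C=O)c(OC=C=C)cc1O[Si](C(C)C)(C(C)C)C(C)C | intermediate
11 | methylzinc (2S,3S)-5-acetyl-2-(prop-1-en-2-yl)-6-[(triisopropylsilyl)oxy]-2,3-dihydro-1-benzofuran-3-olate | C=C(C)[C@@H]1Oc2cc(O[Si](C(C)C)(C(C)C)C(C)C)c(C(C)=O)cc2[C@@H]1O[Zn]C | intermediate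
12 | 1-[(2S,3S)-3-hydroxy-2-(prop-1-en-2-yl)-6-[(triisopropylsilyl)oxy]-2,3-dihydro-1-benzofuran-5-yl]ethan-1-one | C=C(C)[C@@H]1Oc2cc(O[Si](C(C)C)(C(C)C)C(C)C)c(C(C)=O)cc2[C@@H]1O | intermediate
13 | tert-butyl bromoacetate | CC(C)(C)OC(=O)CBr | starting material
14 | diphenyl phosphite | O=[PH](Oc1ccccc1)Oc1ccccc1 | starting material
15 | tert-butyl 2-(diphenoxyphosphoryl)acetate | CC(C)(C)OC(=O)CP(=O)(Oc1ccccc1)Oc1ccccc1 | intermediate
16 | tert-butyl 2-(diphenoxyphosphoryl)propanoate (racemic) | CC(C(=O)OC(C)(C)C)P(=O)(Oc1ccccc1)Oc1ccccc1 | intermediate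
17 | (Z)-but-2-ene-1,4-diyl diacetate | CC(=O)OC/C=C\COC(C)=O | starting material
18 | (1,2,4-trioxolane-3,5-diyl)bis(methylene) diacetate | CC(=O)OCC1OOC(COC(C)=O)O1 | intermediate
19 | 2-oxoethyl acetate | CC(=O)OCC=O | intermediate
20 | tert-butyl (2Z)-4-(acetyloxy)-2-methylbut-2-enoate | CC(=O)OC/C=C(/C)C(=O)OC(C)(C)C | intermediate
21 | (2Z)-4-(acetyloxy)-2-methylbut-2-enoic acid | CC(=O)OC/C=C(/C)C(=O)O | intermediate
22 | (2Z)-4-(acetyloxy)-2-methylbut-2-enoic 2,4,6-trichlorobenzoic anhydride | CC(=O)OC/C=C(/C)C(=O)OC(=O)c1c(Cl)cc(Cl)cc1Cl | intermediate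
23 | (2S,3S)-5-acetyl-2-(prop-1-en-2-yl)-6-[(triisopropylsilyl)oxy]-2,3-dihydro-1-benzofuran-3-yl (2Z)-4-(acetyloxy)-2-methylbut-2-enoate | C=C(C)[C@@H]1Oc2cc(O[Si](C(C)C)(C(C)C)C(C)C)c(C(C)=O)cc2[C@@H]1OC(=O)/C(C)=C\COC(C)=O | intermediate
24 | (2S,3S)-5-acetyl-6-hydroxy-2-(prop-1-en-2-yl)-2,3-dihydro-1-benzofuran-3-yl (2Z)-4-(acetyloxy)-2-methylbut-2-enoate | C=C(C)[C@@H]1Oc2cc(O)c(C(C)=O)cc2[C@@H]1OC(=O)/C(C)=C\COC(C)=O | target

**Step count and risks**

Total step count: 14. Longest linear sequence: 9 steps (steps 1 to 7, 13 and 14).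

Steps most likely to fail:

Step 7. The risk is poor enantiofacial discrimination in the oxidative cyclisation, or slowing of the catalyst by the bulky ligand so that allene oligomerisation takes over. The fallback uses known chemistry and sets out from 10. The ligand-free nickel-catalysed alkylative cyclisation (Ni(cod)2, Me2Zn, THF, 0 °C) should give the cis alcohol as a racemate, that is 12 together with its mirror image 1-[(2R,3R)-3-hydroxy-2-(prop-1-en-2-yl)-6-[(triisopropylsilyl)oxy]-2,3-dihydro-1-benzofuran-5-yl]ethan-1-one F1. An acylative kinetic resolution of this secondary benzylic alcohol follows (chiral isothiourea catalyst benzotetramisole, isobutyric anhydride, i-Pr2NEt, CHCl3, 0 °C), with the catalyst enantiomer chosen so that F1 is the fast-reacting antipode. F1 is converted into (2R,3R)-5-acetyl-2-(prop-1-en-2-yl)-6-[(triisopropylsilyl)oxy]-2,3-dihydro-1-benzofuran-3-yl 2-methylpropanoate F2, and the unreacted alcohol is separated by chromatography. The fallback comes back to the route at 12.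

Step 13. The risk is Z-to-E isomerisation of the activated acyl group through reversible conjugate addition of DMAP, together with elimination across C2–C3 towards the aromatic benzofuran. The fallback sets out from 12 and builds the Z-alkene after the ester bond. Phosphonate 16 is treated with TFA in CH2Cl2 to give 2-(diphenoxyphosphoryl)propanoic acid F3. F3 is coupled with 12 (DCC, catalytic DMAP, CH2Cl2, 0 °C) to give (2S,3S)-5-acetyl-2-(prop-1-en-2-yl)-6-[(triisopropylsilyl)oxy]-2,3-dihydro-1-benzofuran-3-yl 2-(diphenoxyphosphoryl)propanoate F4. Z-selective Horner–Wadsworth–Emmons olefination of F4 with aldehyde 19 (NaH, THF, −78 °C) then comes back to the route at 23; the saturated phosphonoacyl group cannot isomerise and the bulky ester should favour the Z-alkene.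

Step 5. The risk is protonation of the allenyl ether during the acidic unmasking of the acetyl group, leading to loss of acrolein or to capture by the neighbouring hydroxymethyl group, and silyl loss under the base. The fallback sets out from 7 and postpones the unmasking until no allene is left. After the isomerisation with KOt-Bu a neutral work-up gives 8, which is isolated. Oxidation with MnO2 gives 5-(1-ethoxyethenyl)-2-(propa-1,2-dien-1-yloxy)-4-[(triisopropylsilyl)oxy]benzaldehyde F5. The nickel cyclisation of step 7 is run on F5, in which the enol ether is a spectator, to give (2S,3S)-5-(1-ethoxyethenyl)-2-(prop-1-en-2-yl)-6-[(triisopropylsilyl)oxy]-2,3-dihydro-1-benzofuran-3-ol F6. Hydrolysis of the enol ether (pyridinium p-toluenesulfonate, wet acetone, 0 °C) comes back to the route at 12.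

**Further compounds**

F1 | step 7 | 1-[(2R,3R)-3-hydroxy-2-(prop-1-en-2-yl)-6-[(triisopropylsilyl)oxy]-2,3-dihydro-1-benzofuran-5-yl]ethan-1-one | C=C(C)[C@H]1Oc2cc(O[Si](C(C)C)(C(C)C)C(C)C)c(C(C)=O)cc2[C@H]1O
F2 | step 7 | (2R,3R)-5-acetyl-2-(prop-1-en-2-yl)-6-[(triisopropylsilyl)oxy]-2,3-dihydro-1-benzofuran-3-yl 2-methylpropanoate | C=C(C)[C@H]1Oc2cc(O[Si](C(C)C)(C(C)C)C(C)C)c(C(C)=O)cc2[C@H]1OC(=O)C(C)C
F3 | step 13 | 2-(diphenoxyphosphoryl)propanoic acid | CC(C(=O)O)P(=O)(Oc1ccccc1)Oc1ccccc1
F4 | step 13 | (2S,3S)-5-acetyl-2-(prop-1-en-2-yl)-6-[(triisopropylsilyl)oxy]-2,3-dihydro-1-benzofuran-3-yl 2-(diphenoxyphosphoryl)propanoate | C=C(C)[C@@H]1Oc2cc(O[Si](C(C)C)(C(C)C)C(C)C)c(C(C)=O)cc2[C@@H]1OC(=O)C(C)P(=O)(Oc1ccccc1)Oc1ccccc1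
F5 | step 5 | 5-(1-ethoxyethenyl)-2-(propa-1,2-dien-1-yloxy)-4-[(triisopropylsilyl)oxy]benzaldehyde | C=C(OCC)c1cc(C=O)c(OC=C=C)cc1O[Si](C(C)C)(C(C)C)C(C)C
F6 | step 5 | (2S,3S)-5-(1-ethoxyethenyl)-2-(prop-1-en-2-yl)-6-[(triisopropylsilyl)oxy]-2,3-dihydro-1-benzofuran-3-ol | C=C(C)[C@@H]1Oc2cc(O[Si](C(C)C)(C(C)C)C(C)C)c(C(=C)OCC)cc2[C@@H]1O
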